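The numbers in the tables are simulated from invented constants; noise was put on by code.

- E was what I read, and I wanted to know what clock it keeps in Wednesday's and Friday's runs.

| flask | Q | Z | time |
|---|---|---|---|
| Wednesday's | 300 mM | 3.00 mM |  |
| Friday's | 300 mM | 1.50 mM |  |
| Thursday's | 300 mM | 0.650 mM | 4.3 min |

- Wednesday's run (time / min: [E] / mM): 0.19: 12.1; 0.58: 31.6; 1.1: 60.4; 1.8: 88.7; 2.5: 112.4; 3.4: 140.3; 4.3: 162.6
- Friday's run (time / min: [E] / mM): 0.19: 7.1; 0.58: 20.7; 1.1: 32.2; 1.8: 49.3; 2.5: 66.4; 3.4: 81.0; 4.3: 101.7

(standard deviation of a reading: 2 mM)

- Overall: Q -> E, with Z as catalyst.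
- Constant volume, constant temperature.
- Readings of a species count what is bound in complexes too.
- An order is taken over about fifteen percent of the charge, up and down.

* apparent order in [Z] of the starting rate, round the charge of the Wednesday's run (the rate where two percent of its Q have turned into E)
* E in the Thursday's run at 4.3 min, as a share of the Q charged

- I wrote the balance of Z first, since its charge of 3.00 mM on Wednesday was far below the 300 mM of Q.
- If the rate goes with [Z], E follows the catalyst dose, meaning [Z] as charged times the time, and Thursday's run reaches a dose of 0.168 M·s.
- I began with the main step alone, Q to E on Z at a steady rate, so that E was a straight line in dose.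
- Wednesday's first reading gave 21.2 min⁻¹ of E per unit of dose, which put Thursday's run at 19.8 % of its charge.
- That first reading of 12.1 mM carried a scatter of 2 mM, so I held this number loosely.
- Next I let Q fall at first order, and the number dropped to 17.9 %.
- I named nothing for the rest of the bend in the curves, and read it from them at matching doses.
- Friday's reading at a dose of 0.162 M·s gave 18.3 min⁻¹ per unit of dose, and Wednesday's at 0.198 M·s gave 18.3 min⁻¹.
- Thursday's dose lay between those two doses, so I committed to 17.0 % of the charge.
- With E following dose, the rate at a given E scaled with [Z], so I committed to order one in [Z].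
- The forecast gave 0.85 and 17.5 %, and called the rise with [Z] “slightly sub-linear”.
- The flask gave an order of 1.0 and 16.8 % of the charge in Thursday's run.

    Z + Q → E + Z (323.4 L mol⁻¹ min⁻¹)
    2 Q ⇌ Q2, settled at all times (29.20 L mol⁻¹)
    2 Z → 2 Vy (30.54 L mol⁻¹ min⁻¹)

- Thursday's dose of 0.168 M·s gave 50.5 mM of E, or 18.1 min⁻¹ per unit of dose. The clock held on the simulated times too: E reached a quarter of the charge at a dose of 0.267 M·s on Friday and 0.267 M·s on Wednesday. The parking of 2 Q as Q2 is not the reason for the order in [Z], which stays at 1.0 without it. That parking did hold down the height of the curve: without it, E in Thursday's run goes from 16.8 % to 56.6 %.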